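**Remarks on the chemistry (assumptions)**

- The target is addressed in the open 7-hydroxy-4-keto form that is drawn; a transannular C4/C7 hemiketal would be a ring-chain tautomer of the same compound.
- C3, α to the C4 ketone, is treated as thermodynamically controlled; the drawn configuration is assumed to be the favoured one for the β-keto ester 31 as for the target.
- Locants C1–C13 follow the carbocycle numbering defined in the analysis (C14 = methyl on C7, C15 = hydroxymethyl carbon on C3); systematic names of the bicycles use cyclodeca[b]furan locants.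

## Analysis of the target

CNP0219400.1 (36) is a germacranolide-type bicycle. Its ten-membered carbocycle is numbered C1 (lactone O–CH), C2 (CH2), C3 (CH bearing C15), C4 (ketone), C5=C6 (cis alkene), C7 (C(CH3)OH), C8 (CH2), C9 (CH–O-angelate) and C10 (ring-fusion CH); it is trans-fused across C1/C10 to an α-methylene-γ-butyrolactone made of the ring oxygen, C12 (carbonyl) and C11 (bearing the exocyclic methylene C13). There are five stereocentres, 1R, 3S, 7R, 9R and 10S in this numbering. C9, C10 and C1 are contiguous (9,10-syn along the chain through C11, H1/H10 trans), C7 is a quaternary carbinol 1,3-anti to the C9 oxygen, and C3 is isolated and epimerisable. The sensitive groups are the exocyclic methylene lactone (Michael acceptor, open to conjugate reduction), the angelate (isomerises to the tiglate under nucleophilic acylation conditions), the cis-enone with a γ-tertiary hydroxyl, the β-hydroxy ketone at C3/C4/C15 (retro-aldol, dehydration) and the acyloxy group at C9, which as a free hydroxyl could take over the lactone. The difficulty is to close a medium ring containing a cis-alkene in the presence of several electron-poor alkenes, and to relate C7 to C9/C10 across a methylene group. The strategy rests on two features: C3 lies between the C4 carbonyl and C15 and can therefore be the central carbon of a β-keto ester, and C1 carries the lactone oxygen next to C2. Joining C3 to C2 of a C1=C2 vinyl group then leaves a reactive centre at C1 within reach of the C12 carboxyl group, so one operation can close both the carbocycle (C2–C3) and the lactone (C1–O).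

## Retrosynthetic reasoning

**36 to 31 (no skeletal bond cut).** The hydroxymethyl ketone of 36 is traced back to the β-keto ester 31. An ester cannot be reduced beside the free C4 ketone, and the corresponding β-keto acid would decarboxylate, so the ketone is parked as a carbinol. Thus 36 comes from triol 35 by oxidation of its only allylic hydroxyl, 35 from acid 33 by reduction of the activated carboxyl group, 33 from ester 32 by fluoride-induced loss of both silicon groups, and 32 from 31 by 1,2-reduction. The angelate is already present in 31, so no hydroxyl next to the lactone is ever free and no selective acylation among several hydroxyls is needed at the end.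

**31 to 28 (C2–C3 and C1–O).** Both bonds are cut together. This removes both rings and the stereocentres C1 and C3 at once and leaves the acyclic keto acid 28, in which C3 is a β-keto ester methylene, C1=C2 is a vinyl group and C12 is a free acid. A cut at C9–C10 or C1–C10 would instead require C1 and C3 to be carried through a long chain synthesis. Forward, the C3 radical 29 must choose the vinyl terminus, and the ring radical 30 must be oxidised and captured by the carboxylate before it does anything else.

**28 to 21 and 23 (C3–C4).** Keto acid 28 comes from hydroxy acid 27 by oxidation, placed last because the cis-enone β-keto ester is the most fragile intermediate. 27 comes from diester 25 by cleaving the tert-butyl ester, and 25 from the cis-enal 21 and the enolate 24 of acetate 23 (made from 22) by an aldol addition. The aldol/oxidation pair is preferred to acylation chemistry at C4 because it needs no activated cis-enoic acid derivative that could isomerise.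

**21 to 17 and 18 (C9–O acyl, C4 oxidation level).** The aldehyde of 21 is the oxidised form of the primary silyl ether in 20, which is cleaved selectively beside the tertiary one. The angelate of 20 comes from alcohol 17 and angelic acid (18) through the mixed anhydride 19, at a stage where C9–OH is the only free hydroxyl.

**17 to 11 and 15 (C9–C10).** This cut delivers the skipped diene with its acrylate in one step: the allylindium 16 derived from bromide 15 adds through its γ-carbon to aldehyde 11. The reagent geometry sets the 9,10-syn relationship; the relationship to C7 is the weak point and is dealt with by separation.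

**15 to 12 and 13.** The bromide is the allylic transposition product of the carbinol 14, itself the coupling product of acrolein (12) and tert-butyl acrylate (13). The tert-butyl ester is chosen because the γ-hydroxy ester 17 must not lactonise onto C9.

**11 to 5 and 6 (C4–C5, C5=C6).** Aldehyde 11 is unmasked from dithiane 10, the bis-silyl ether of the cis-enediol 9, which is the reduction product of butenolide 8. The butenolide arises from hydroxy aldehyde 5 and the ketene ylide 6 through the ester ylide 7; its five-membered ring fixes the cis geometry of C5=C6 without a selective olefination or an alkyne semi-reduction.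

**5 to 1 and 2 (C8–C9).** Aldehyde 5 is the oxidation product of diol 4, which comes from (S)-2-methylglycidol (1) by epoxide opening with the anion 3 of 1,3-dithiane (2). This brings C7 from the chiral pool and C9 as a masked aldehyde.

## Alternatives that were turned down

**Alternative 1:** The C1–C10 bond is disconnected. In the forward sense the thirteen-membered allylic ether stannane A1 undergoes tin–lithium exchange at C1, and the α-alkoxy carbanion rearranges by a [2,3]-Wittig shift to the ten-membered homoallylic alcohol A2, creating the C11=C13 methylene at the same time. In its favour, contraction of a relatively unstrained large-ring ether to a ten-membered carbocycle is a known route to germacranoid rings, so on precedent for ring formation it is stronger than the chosen route. Against it here, the organolithium step tolerates neither the ketone nor any ester: C4 must be a protected carbinol, C12 an alcohol and C9 an ether. After the key step the lactone has to be built by oxidising C12, the C4 ketone restored and the angelate introduced, each with its own protecting-group step. The relative configuration of C1 and C10 depends on the geometry of the ring alkene and on the folding of the transition state, neither of which the substrate secures. The chosen route offers, in place of precedent, a closure that delivers ring and lactone at their final oxidation level from a shorter acyclic chain.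

**Alternative 2:** The C4–O and C7–O bonds are disconnected from the ring diene A3. Forward, sensitised photo-oxygenation adds across C4 and C7 in a [4+2] sense to give the bridged endoperoxide A4, whose base-induced opening can only remove the C4 hydrogen and so would give the C4 ketone, the C7 carbinol and the cis-alkene together. On installing this oxygenation pattern it is stronger than the chosen route, which needs a reduction/reoxidation detour at C4. It does not, however, solve the ten-membered ring: A3 must itself come from another macrocyclisation. The face of the flexible diene that is attacked decides C7 and is not controlled by anything nearby. The trisubstituted diene terminus carries allylic hydrogens, so an ene reaction competes, and the s-cis diene geometry is strained in a ten-membered ring. The chosen strategy takes C7 from the chiral pool and uses its key step for the ring.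

**Alternative 3:** The C9–C10 bond is disconnected. Forward, a divalent chromium salt converts the bromomethyl butenolide aldehyde A5 into an allylchromium species that adds through C10 to the C9 aldehyde, closing the ring and forming the exocyclic methylene in A6. Polar chromium-mediated ring closures of this kind are chemoselective and established for medium rings, so on reliability of the closure it is stronger than a radical macrocyclisation. Against it, the cyclic transition state delivers the C9 epimer, so the angelate would have to be introduced with inversion by a Mitsunobu reaction with 18 on a hindered alcohol flanked by C10, where elimination competes. The free C9 alkoxide next to the lactone also invites translactonisation. In addition A5 must carry C1 and the epimerisable, β-oxygenated C3 centre through a long linear sequence beside a cis-enone. The chosen route sets and acylates C9 before ring closure and creates C1 and C3 in the key step; the price is lower precedent.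

Key step: step 16

## Route

Step 1
Reactants: 1 (S)-2-methylglycidol; 2 1,3-dithiane
Product: 4 (2R)-3-(1,3-dithian-2-yl)-2-methylpropane-1,2-diol, via 2-lithio-1,3-dithiane 3 (not isolated)
Conditions: 2 (2.6 equiv), n-BuLi (2.5 equiv), THF, −30 °C; then 1, THF/DMPU, −30 → 0 °C; H2O
Reagents that add atoms: none
Why: Epoxide opening by the dithiane anion (umpolung, SN2 at the unsubstituted oxirane carbon): the first equivalent of 3 only deprotonates the hydroxyl of 1, the second opens the ring and brings in C9 as a masked aldehyde. C7 is not a reacting centre, and a Payne shift of the alkoxide is degenerate and returns the same enantiomer, so the configuration of 1 is carried over (the descriptor becomes R only because the priorities change).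

Step 2
Reactants: 4 (2R)-3-(1,3-dithian-2-yl)-2-methylpropane-1,2-diol
Product: 5 (2R)-3-(1,3-dithian-2-yl)-2-hydroxy-2-methylpropanal
Conditions: SO3·pyridine, DMSO, i-Pr2NEt, CH2Cl2, 0 °C
Reagents that add atoms: none
Why: Parikh–Doering oxidation: only the primary hydroxyl can be oxidised, the activated sulfoxide leaves the thioacetal sulfur alone, and the quaternary α-carbon excludes epimerisation.

Step 3
Reactants: 5 (2R)-3-(1,3-dithian-2-yl)-2-hydroxy-2-methylpropanal; 6 (triphenylphosphoranylidene)ketene Ph3P=C=C=O
Product: 8 (5R)-5-(1,3-dithian-2-ylmethyl)-5-methylfuran-2(5H)-one, via phosphoranylidene acetate ester 7 (not isolated)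
Conditions: 6 (1.2 equiv), toluene, 90 °C
Reagents that add atoms: none
Why: The tertiary hydroxyl adds across the ketene C=C bond of 6 to give the stabilised ester ylide 7, which closes by intramolecular Wittig olefination on the neighbouring aldehyde. The five-membered ring can only hold a cis double bond, so the C5=C6 geometry is fixed here.

Step 4
Reactants: 8 (5R)-5-(1,3-dithian-2-ylmethyl)-5-methylfuran-2(5H)-one
Product: 9 (2Z,4R)-5-(1,3-dithian-2-yl)-4-methylpent-2-ene-1,4-diol
Conditions: i-Bu2AlH (3.5 equiv), CH2Cl2, −78 → 0 °C; aq. KNaC4H4O6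
Reagents that add atoms: none
Why: Exhaustive 1,2-reduction of the unsaturated lactone carbonyl by two hydride transfers gives the cis-enediol; the alkene geometry is inherited from the ring and the dithioacetal is inert to the aluminium hydride.

Step 5
Reactants: 9 (2Z,4R)-5-(1,3-dithian-2-yl)-4-methylpent-2-ene-1,4-diol
Product: 10 2-[(2R,3Z)-2-methyl-2,5-bis(triethylsilyloxy)pent-3-en-1-yl]-1,3-dithiane
Conditions: Et3SiOTf (2.5 equiv), 2,6-lutidine, CH2Cl2, −78 → 0 °C
Reagents that add atoms: triethylsilyl trifluoromethanesulfonate, CC[Si](CC)(CC)OS(=O)(=O)C(F)(F)F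
Why: Silyl triflate with a hindered pyridine base silylates both the primary and the tertiary hydroxyl. The primary silyl ether is chosen because it can later be oxidised directly (step 11), the tertiary one because it lasts until fluoride is used (step 18).

Step 6
Reactants: 10 2-[(2R,3Z)-2-methyl-2,5-bis(triethylsilyloxy)pent-3-en-1-yl]-1,3-dithiane
Product: 11 (3R,4Z)-3-methyl-3,6-bis(triethylsilyloxy)hex-4-enal
Conditions: MeI, CaCO3, MeCN/H2O (9:1), 45 °C
Reagents that add atoms: water, O
Why: S-Methylation and hydrolysis of the dithioacetal under carbonate buffering release the aldehyde without acid, so both silyl ethers and the cis-alkene persist.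

Step 7
Reactants: 12 acrolein; 13 tert-butyl acrylate
Product: 14 tert-butyl 3-hydroxy-2-methylidenepent-4-enoate (racemic)
Conditions: DABCO (0.2 equiv), 13 (3 equiv, neat), 0 °C → rt
Reagents that add atoms: none
Why: Morita–Baylis–Hillman reaction: the amine adds to the acrylate, the resulting enolate attacks the aldehyde carbon of acrolein (1,2-addition) and the amine is expelled; excess 13 makes the acrylate, not acrolein, the donor. The carbinol centre is formed racemic and is erased in step 8.

Step 8
Reactants: 14 tert-butyl 3-hydroxy-2-methylidenepent-4-enoate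
Product: 15 tert-butyl (2Z)-2-(bromomethyl)penta-2,4-dienoate
Conditions: NBS, Me2S, CH2Cl2, 0 °C → rt
Reagents that add atoms: N-bromosuccinimide, O=C1CCC(=O)N1Br
Why: Corey–Kim-type activation of the doubly allylic alcohol and return of bromide with allylic transposition (SN2') give the conjugated dienoate without acid that would cleave the tert-butyl ester. The trisubstituted alkene settles with the vinyl group trans to the ester, which is the (2Z) bromide.

Step 9
Reactants: 11 (3R,4Z)-3-methyl-3,6-bis(triethylsilyloxy)hex-4-enal; 15 tert-butyl (2Z)-2-(bromomethyl)penta-2,4-dienoate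
Product: 17 tert-butyl (3R,4R,6R,7Z)-3-ethenyl-4-hydroxy-6-methyl-2-methylidene-6,9-bis(triethylsilyloxy)non-7-enoate, via allylindium dibromide 16 (not isolated)
Conditions: In powder (1.5 equiv), 15 (1.5 equiv), DMF, 0 °C → rt; aq. NaHCO3
Reagents that add atoms: none
Why: Indium-mediated Barbier allylation: 16 adds through its γ-carbon in a chair Zimmerman–Traxler transition state with the aldehyde chain equatorial and the γ-vinyl group (cis to CH2In) axial, which gives the 9,10-syn adduct and the 2-substituted acrylate in one step; the 1,5-metallotropic isomer of 16 leads to the same diastereomer. The β-silyloxy quaternary C7 is expected to give only a modest 1,3-anti bias, so the 7,9-anti adduct 17 is separated by chromatography from the other syn diastereomer (opposite at both C9 and C10). The tert-butyl ester keeps the γ-hydroxy ester from lactonising.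

Step 10
Reactants: 17 tert-butyl (3R,4R,6R,7Z)-3-ethenyl-4-hydroxy-6-methyl-2-methylidene-6,9-bis(triethylsilyloxy)non-7-enoate; 18 angelic acid [(2Z)-2-methylbut-2-enoic acid]
Product: 20 tert-butyl (3R,4R,6R,7Z)-3-ethenyl-6-methyl-4-{[(2Z)-2-methylbut-2-enoyl]oxy}-2-methylidene-6,9-bis(triethylsilyloxy)non-7-enoate, via angelic 2,4,6-trichlorobenzoic anhydride 19 (not isolated)
Conditions: 18, 2,4,6-Cl3C6H2COCl, Et3N, toluene, rt; then 17, 80 °C
Reagents that add atoms: none
Why: Yamaguchi-type esterification through the mixed anhydride 19 without a nucleophilic catalyst, the conditions under which (Z)-2-methylbut-2-enoates form without addition–elimination isomerisation to the tiglate. C9–OH is the only free hydroxyl, and acylating it now means that no hydroxyl next to the future lactone is ever set free.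

Step 11
Reactants: 20 tert-butyl (3R,4R,6R,7Z)-3-ethenyl-6-methyl-4-{[(2Z)-2-methylbut-2-enoyl]oxy}-2-methylidene-6,9-bis(triethylsilyloxy)non-7-enoate
Product: 21 tert-butyl (3R,4R,6R,7Z)-3-ethenyl-6-methyl-4-{[(2Z)-2-methylbut-2-enoyl]oxy}-2-methylidene-9-oxo-6-(triethylsilyloxy)non-7-enoate
Conditions: (COCl)2, DMSO, CH2Cl2, −78 → −40 °C; Et3N, −78 → −20 °C
Reagents that add atoms: none
Why: Swern conditions convert primary triethylsilyl ethers directly into aldehydes (silicon–oxygen cleavage by the activated sulfoxide, then base-induced elimination), while the tertiary silyl ether is too hindered to react. The cis geometry is kept because C6 is shielded by the quaternary C7 against the conjugate addition that would isomerise it; 21 is used crude.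

Step 12
Reactants: 22 2-(trimethylsilyl)ethanol
Product: 23 2-(trimethylsilyl)ethyl acetate
Conditions: Ac2O, pyridine, DMAP (cat.), CH2Cl2, rt
Reagents that add atoms: acetic anhydride, CC(=O)OC(C)=O
Why: Acylation of a primary alcohol under nucleophilic catalysis; the acetate supplies C3 and C15 together with the fluoride-labile ester group.

Step 13
Reactants: 21 tert-butyl (3R,4R,6R,7Z)-3-ethenyl-6-methyl-4-{[(2Z)-2-methylbut-2-enoyl]oxy}-2-methylidene-9-oxo-6-(triethylsilyloxy)non-7-enoate; 23 2-(trimethylsilyl)ethyl acetate
Product: 25 1-tert-butyl 11-[2-(trimethylsilyl)ethyl] (3R,4R,6R,7Z)-3-ethenyl-9-hydroxy-6-methyl-4-{[(2Z)-2-methylbut-2-enoyl]oxy}-2-methylidene-6-(triethylsilyloxy)undec-7-enedioate (both C9 epimers), via lithium enolate 24 (not isolated)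
Conditions: 23, LiN(i-Pr)2, THF, −78 °C; then 21, −78 °C, 15 min; AcOH
Reagents that add atoms: none
Why: Aldol addition of the lithium ester enolate 24 to the aldehyde at −78 °C; 1,2-addition to the aldehyde is much faster than conjugate addition to the hindered tert-butyl 2-substituted acrylate or to the angelate. The new carbinol centre (C4 of the carbocycle) is not controlled and need not be, because it is oxidised in step 15.

Step 14
Reactants: 25 1-tert-butyl 11-[2-(trimethylsilyl)ethyl] (3R,4R,6R,7Z)-3-ethenyl-9-hydroxy-6-methyl-4-{[(2Z)-2-methylbut-2-enoyl]oxy}-2-methylidene-6-(triethylsilyloxy)undec-7-enedioate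
Product: 27 (3R,4R,6R,7Z)-3-ethenyl-9-hydroxy-6-methyl-4-{[(2Z)-2-methylbut-2-enoyl]oxy}-2-methylidene-11-oxo-6-(triethylsilyloxy)-11-[2-(trimethylsilyl)ethoxy]undec-7-enoic acid (both C9 epimers), via bis(trimethylsilyl) derivative 26 (not isolated)
Conditions: Me3SiOTf (4 equiv), 2,6-lutidine (6 equiv), CH2Cl2, 0 °C; then aq. citric acid, MeOH, 0 °C
Reagents that add atoms: none
Why: Silyl triflate-mediated cleavage of the tert-butyl ester (silylation of the carbonyl oxygen, loss of 2-methylpropene) gives the silyl ester, and the free hydroxyl is silylated in passing (26); mild acid hydrolysis then frees the acid and the carbinol. The tertiary triethylsilyl ether, the primary 2-silylethyl ester and the angelate do not ionise under these buffered conditions.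

Step 15
Reactants: 27 (3R,4R,6R,7Z)-3-ethenyl-9-hydroxy-6-methyl-4-{[(2Z)-2-methylbut-2-enoyl]oxy}-2-methylidene-11-oxo-6-(triethylsilyloxy)-11-[2-(trimethylsilyl)ethoxy]undec-7-enoic acid
Product: 28 (3R,4R,6R,7Z)-3-ethenyl-6-methyl-4-{[(2Z)-2-methylbut-2-enoyl]oxy}-2-methylidene-9,11-dioxo-6-(triethylsilyloxy)-11-[2-(trimethylsilyl)ethoxy]undec-7-enoic acid
Conditions: Dess–Martin periodinane, CH2Cl2, 0 °C → rt
Reagents that add atoms: none
Why: Dess–Martin oxidation of the allylic secondary alcohol under neutral conditions gives the cis-enone β-keto ester without base that could isomerise the alkene or the skipped diene; the free acid is tolerated. 28 is used at once.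

Step 16
Reactants: 28 (3R,4R,6R,7Z)-3-ethenyl-6-methyl-4-{[(2Z)-2-methylbut-2-enoyl]oxy}-2-methylidene-9,11-dioxo-6-(triethylsilyloxy)-11-[2-(trimethylsilyl)ethoxy]undec-7-enoic acid
Product: 31 2-(trimethylsilyl)ethyl (3aS,4R,6R,7Z,10R,11aR)-6-methyl-4-{[(2Z)-2-methylbut-2-enoyl]oxy}-3-methylidene-2,9-dioxo-6-(triethylsilyloxy)-2,3,3a,4,5,6,9,10,11,11a-decahydrocyclodeca[b]furan-10-carboxylate, via C3 radical 29 (not isolated), via ten-membered C1 radical 30 (not isolated)
Conditions: Mn(OAc)3·2H2O (2.2 equiv), Cu(OAc)2·H2O (1.0 equiv), KOAc (2 equiv), degassed AcOH, 35 °C; 28 added by syringe pump over 10 h (final 2 mM)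
Reagents that add atoms: none
Why: Proposed new method: Mn(OAc)3 (trivalent manganese) oxidises the enol of the β-keto ester in 28 to the electrophilic C3 radical 29, which adds to the unsubstituted terminus C2 of the C1=C2 vinyl group in a 10-endo-trig closure to give the secondary ring radical 30; Cu(OAc)2 (divalent copper), already ligated by the C12 carboxylate, oxidises this radical to an alkylcopper species that collapses with C1–O bond formation (5-exo closure of the lactone), so both rings arise in one operation. The closest known reaction types are the Mn(OAc)3/Cu(OAc)2 oxidative cyclisations of unsaturated β-keto esters to five- and six-membered rings, the Mn(OAc)3 γ-lactone annulation in which a γ-carboxy secondary radical is oxidatively lactonised, and endo-selective radical macrocyclisations onto terminal alkenes; their combination in a ten-membered closure has not been shown. Chemoselectivity rests on polarity and sterics: the dicarbonyl-stabilised radical is electrophilic, the acrylic acid, enone and angelate alkenes are electron-poor and substituted, and only the vinyl group offers an unhindered, comparatively electron-rich terminus, attack at C2 giving the more stable secondary radical. Slow addition at high dilution suppresses intermolecular addition, and the cis-alkene and the substituents at C7, C9 and C10 limit the conformations of the chain. C1 is set in the lactonisation: the carboxylate on C11 reaches the planar C1 centre in the rotamer that keeps C2 anti to C9 about the C1–C10 bond, the low-strain arrangement of the ten-membered ring, which gives the trans-fused lactone (H1 and H10 trans). C3 is formed as an enolisable β-keto ester centre and is expected to settle under the acidic conditions in the favoured configuration that is drawn. The step also needs 31, which still carries a C3–H, to be oxidised more slowly than 28; the slower enolisation of a ring-bound, α-substituted β-keto ester and the limit of about two equivalents of oxidant are relied on for that.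

Step 17
Reactants: 31 2-(trimethylsilyl)ethyl (3aS,4R,6R,7Z,10R,11aR)-6-methyl-4-{[(2Z)-2-methylbut-2-enoyl]oxy}-3-methylidene-2,9-dioxo-6-(triethylsilyloxy)-2,3,3a,4,5,6,9,10,11,11a-decahydrocyclodeca[b]furan-10-carboxylate
Product: 32 2-(trimethylsilyl)ethyl (3aS,4R,6R,7Z,10R,11aR)-9-hydroxy-6-methyl-4-{[(2Z)-2-methylbut-2-enoyl]oxy}-3-methylidene-2-oxo-6-(triethylsilyloxy)-2,3,3a,4,5,6,9,10,11,11a-decahydrocyclodeca[b]furan-10-carboxylate (both C9 epimers)
Conditions: NaBH4, CeCl3·7H2O, MeOH/THF, −78 °C
Reagents that add atoms: none
Why: Luche reduction: the cerium-modified borohydride attacks the ketone carbonyl (1,2) and not the exocyclic methylene lactone or the esters. It removes the β-keto ester so that the ester can be cleaved without decarboxylation, and it fixes C3; the new carbinol centre is irrelevant because it is reoxidised in step 20.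

Step 18
Reactants: 32 2-(trimethylsilyl)ethyl (3aS,4R,6R,7Z,10R,11aR)-9-hydroxy-6-methyl-4-{[(2Z)-2-methylbut-2-enoyl]oxy}-3-methylidene-2-oxo-6-(triethylsilyloxy)-2,3,3a,4,5,6,9,10,11,11a-decahydrocyclodeca[b]furan-10-carboxylate
Product: 33 (3aS,4R,6R,7Z,10R,11aR)-6,9-dihydroxy-6-methyl-4-{[(2Z)-2-methylbut-2-enoyl]oxy}-3-methylidene-2-oxo-2,3,3a,4,5,6,9,10,11,11a-decahydrocyclodeca[b]furan-10-carboxylic acid (both C9 epimers)
Conditions: (Me2N)3S+ Me3SiF2− (TASF, 3 equiv), DMF, 0 °C → rt; dil. aq. HCl to pH 4
Reagents that add atoms: none
Why: Fluoride attacks silicon: the 2-silylethyl ester fragments to the carboxylate, ethene and the silyl fluoride, and the tertiary triethylsilyl ether is cleaved in the same operation. The anhydrous, weakly basic fluoride source leaves the lactone, the angelate and the β-hydroxy acid untouched.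

Step 19
Reactants: 33 (3aS,4R,6R,7Z,10R,11aR)-6,9-dihydroxy-6-methyl-4-{[(2Z)-2-methylbut-2-enoyl]oxy}-3-methylidene-2-oxo-2,3,3a,4,5,6,9,10,11,11a-decahydrocyclodeca[b]furan-10-carboxylic acid
Product: 35 (3aS,4R,6R,7Z,10S,11aR)-6,9-dihydroxy-10-(hydroxymethyl)-6-methyl-3-methylidene-2-oxo-2,3,3a,4,5,6,9,10,11,11a-decahydrocyclodeca[b]furan-4-yl (2Z)-2-methylbut-2-enoate (both C9 epimers), via isobutyl carbonic anhydride 34 (not isolated)
Conditions: i-BuOCOCl, N-methylmorpholine, THF, −15 °C; then NaBH4, H2O, −15 °C, 10 min
Reagents that add atoms: none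
Why: Mixed carbonic anhydride activation and borohydride reduction: the anhydride carbonyl is reduced within minutes at −15 °C whereas the lactone and angelate carbonyls are not, and the short contact time keeps conjugate reduction of the methylene lactone down. The chloroformate reacts with the carboxylate far faster than with the secondary and tertiary hydroxyls.

Step 20
Reactants: 35 (3aS,4R,6R,7Z,10S,11aR)-6,9-dihydroxy-10-(hydroxymethyl)-6-methyl-3-methylidene-2-oxo-2,3,3a,4,5,6,9,10,11,11a-decahydrocyclodeca[b]furan-4-yl (2Z)-2-methylbut-2-enoate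
Product: 36 target CNP0219400.1: (3aS,4R,6R,7Z,10S,11aR)-6-hydroxy-10-(hydroxymethyl)-6-methyl-3-methylidene-2,9-dioxo-2,3,3a,4,5,6,9,10,11,11a-decahydrocyclodeca[b]furan-4-yl (2Z)-2-methylbut-2-enoate
Conditions: MnO2 (activated, 20 equiv), CH2Cl2, rt
Reagents that add atoms: none
Why: MnO2 oxidises only the allylic secondary hydroxyl; the primary (non-allylic) and tertiary hydroxyls are inert and the ring holds the alkene cis. Both carbinol epimers converge on the enone, and C3 keeps the configuration carried from 31.

## Compound list

1 | (S)-2-methylglycidol | C[C@]1(CO)CO1 | starting material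
2 | 1,3-dithiane | C1CSCSC1 | starting material
3 | 2-lithio-1,3-dithiane | [Li]C1SCCCS1 | intermediate
4 | (2R)-3-(1,3-dithian-2-yl)-2-methylpropane-1,2-diol | C[C@](O)(CO)CC1SCCCS1 | intermediate
5 | (2R)-3-(1,3-dithian-2-yl)-2-hydroxy-2-methylpropanal | C[C@](O)(C=O)CC1SCCCS1 | intermediate
6 | (triphenylphosphoranylidene)ketene | O=C=C=P(c1ccccc1)(c1ccccc1)c1ccccc1 | starting material
7 | (2R)-1-(1,3-dithian-2-yl)-2-methyl-3-oxopropan-2-yl (triphenylphosphoranylidene)acetate | C[C@](OC(=O)C=P(c1ccccc1)(c1ccccc1)c1ccccc1)(C=O)CC1SCCCS1 | intermediate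
8 | (5R)-5-(1,3-dithian-2-ylmethyl)-5-methylfuran-2(5H)-one | C[C@]1(CC2SCCCS2)OC(=O)C=C1 | intermediate
9 | (2Z,4R)-5-(1,3-dithian-2-yl)-4-methylpent-2-ene-1,4-diol | C[C@](O)(/C=C\CO)CC1SCCCS1 | intermediate
10 | 2-[(2R,3Z)-2-methyl-2,5-bis(triethylsilyloxy)pent-3-en-1-yl]-1,3-dithiane | C[C@](O[Si](CC)(CC)CC)(/C=C\CO[Si](CC)(CC)CC)CC1SCCCS1 | intermediate
11 | (3R,4Z)-3-methyl-3,6-bis(triethylsilyloxy)hex-4-enal | C[C@](O[Si](CC)(CC)CC)(/C=C\CO[Si](CC)(CC)CC)CC=O | intermediate
12 | acrolein | C=CC=O | starting material
13 | tert-butyl acrylate | C=CC(=O)OC(C)(C)C | starting material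
14 | tert-butyl 3-hydroxy-2-methylidenepent-4-enoate (racemic) | C=CC(O)C(=C)C(=O)OC(C)(C)C | intermediate
15 | tert-butyl (2Z)-2-(bromomethyl)penta-2,4-dienoate | C=C/C=C(\CBr)C(=O)OC(C)(C)C | intermediate
16 | tert-butyl (2Z)-2-[(dibromoindiganyl)methyl]penta-2,4-dienoate (allylindium dibromide, simplest formulation) | C=C/C=C(\C[In](Br)Br)C(=O)OC(C)(C)C | intermediate
17 | tert-butyl (3R,4R,6R,7Z)-3-ethenyl-4-hydroxy-6-methyl-2-methylidene-6,9-bis(triethylsilyloxy)non-7-enoate | C=C[C@@H]([C@H](O)C[C@@](C)(O[Si](CC)(CC)CC)/C=C\CO[Si](CC)(CC)CC)C(=C)C(=O)OC(C)(C)C | intermediate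
18 | angelic acid, (2Z)-2-methylbut-2-enoic acid | C/C=C(/C)C(=O)O | starting material
19 | (2Z)-2-methylbut-2-enoic 2,4,6-trichlorobenzoic anhydride | C/C=C(/C)C(=O)OC(=O)c1c(Cl)cc(Cl)cc1Cl | intermediate
20 | tert-butyl (3R,4R,6R,7Z)-3-ethenyl-6-methyl-4-{[(2Z)-2-methylbut-2-enoyl]oxy}-2-methylidene-6,9-bis(triethylsilyloxy)non-7-enoate | C=C[C@@H]([C@H](OC(=O)/C(C)=C\C)C[C@@](C)(O[Si](CC)(CC)CC)/C=C\CO[Si](CC)(CC)CC)C(=C)C(=O)OC(C)(C)C | intermediate
21 | tert-butyl (3R,4R,6R,7Z)-3-ethenyl-6-methyl-4-{[(2Z)-2-methylbut-2-enoyl]oxy}-2-methylidene-9-oxo-6-(triethylsilyloxy)non-7-enoate | C=C[C@@H]([C@H](OC(=O)/C(C)=C\C)C[C@@](C)(O[Si](CC)(CC)CC)/C=C\C=O)C(=C)C(=O)OC(C)(C)C | intermediate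
22 | 2-(trimethylsilyl)ethanol | C[Si](C)(C)CCO | starting material
23 | 2-(trimethylsilyl)ethyl acetate | CC(=O)OCC[Si](C)(C)C | intermediate
24 | lithium 1-[2-(trimethylsilyl)ethoxy]ethenolate | [Li]OC(=C)OCC[Si](C)(C)C | intermediate
25 | 1-tert-butyl 11-[2-(trimethylsilyl)ethyl] (3R,4R,6R,7Z)-3-ethenyl-9-hydroxy-6-methyl-4-{[(2Z)-2-methylbut-2-enoyl]oxy}-2-methylidene-6-(triethylsilyloxy)undec-7-enedioate (both C9 epimers) | C=C[C@@H]([C@H](OC(=O)/C(C)=C\C)C[C@@](C)(O[Si](CC)(CC)CC)/C=C\C(O)CC(=O)OCC[Si](C)(C)C)C(=C)C(=O)OC(C)(C)C | intermediate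
26 | trimethylsilyl ester and 9-O-trimethylsilyl ether of 27 | C=C[C@@H]([C@H](OC(=O)/C(C)=C\C)C[C@@](C)(O[Si](CC)(CC)CC)/C=C\C(O[Si](C)(C)C)CC(=O)OCC[Si](C)(C)C)C(=C)C(=O)O[Si](C)(C)C | intermediate
27 | (3R,4R,6R,7Z)-3-ethenyl-9-hydroxy-6-methyl-4-{[(2Z)-2-methylbut-2-enoyl]oxy}-2-methylidene-11-oxo-6-(triethylsilyloxy)-11-[2-(trimethylsilyl)ethoxy]undec-7-enoic acid (both C9 epimers) | C=C[C@@H]([C@H](OC(=O)/C(C)=C\C)C[C@@](C)(O[Si](CC)(CC)CC)/C=C\C(O)CC(=O)OCC[Si](C)(C)C)C(=C)C(=O)O | intermediate
28 | (3R,4R,6R,7Z)-3-ethenyl-6-methyl-4-{[(2Z)-2-methylbut-2-enoyl]oxy}-2-methylidene-9,11-dioxo-6-(triethylsilyloxy)-11-[2-(trimethylsilyl)ethoxy]undec-7-enoic acid | C=C[C@@H]([C@H](OC(=O)/C(C)=C\C)C[C@@](C)(O[Si](CC)(CC)CC)/C=C\C(=O)CC(=O)OCC[Si](C)(C)C)C(=C)C(=O)O | intermediate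
29 | C3 radical of 28 (radical at the carbon between ketone and ester) | C=C[C@@H]([C@H](OC(=O)/C(C)=C\C)C[C@@](C)(O[Si](CC)(CC)CC)/C=C\C(=O)[CH]C(=O)OCC[Si](C)(C)C)C(=C)C(=O)O | intermediate
30 | ten-membered C1 radical (C2–C3 closed, acid still free) | C=C(C(=O)O)[C@H]1[CH]CC(C(=O)OCC[Si](C)(C)C)C(=O)/C=C\[C@](C)(O[Si](CC)(CC)CC)C[C@H]1OC(=O)/C(C)=C\C | intermediate
31 | 2-(trimethylsilyl)ethyl (3aS,4R,6R,7Z,10R,11aR)-6-methyl-4-{[(2Z)-2-methylbut-2-enoyl]oxy}-3-methylidene-2,9-dioxo-6-(triethylsilyloxy)-2,3,3a,4,5,6,9,10,11,11a-decahydrocyclodeca[b]furan-10-carboxylate | C=C1C(=O)O[C@@H]2C[C@@H](C(=O)OCC[Si](C)(C)C)C(=O)/C=C\[C@](C)(O[Si](CC)(CC)CC)C[C@@H](OC(=O)/C(C)=C\C)[C@@H]12 | intermediate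
32 | 2-(trimethylsilyl)ethyl (3aS,4R,6R,7Z,10R,11aR)-9-hydroxy-6-methyl-4-{[(2Z)-2-methylbut-2-enoyl]oxy}-3-methylidene-2-oxo-6-(triethylsilyloxy)-2,3,3a,4,5,6,9,10,11,11a-decahydrocyclodeca[b]furan-10-carboxylate (both C9 epimers) | C=C1C(=O)O[C@@H]2C[C@@H](C(=O)OCC[Si](C)(C)C)C(O)/C=C\[C@](C)(O[Si](CC)(CC)CC)C[C@@H](OC(=O)/C(C)=C\C)[C@@H]12 | intermediate
33 | (3aS,4R,6R,7Z,10R,11aR)-6,9-dihydroxy-6-methyl-4-{[(2Z)-2-methylbut-2-enoyl]oxy}-3-methylidene-2-oxo-2,3,3a,4,5,6,9,10,11,11a-decahydrocyclodeca[b]furan-10-carboxylic acid (both C9 epimers) | C=C1C(=O)O[C@@H]2C[C@@H](C(=O)O)C(O)/C=C\[C@](C)(O)C[C@@H](OC(=O)/C(C)=C\C)[C@@H]12 | intermediate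
34 | isobutyl carbonic anhydride of 33 | C=C1C(=O)O[C@@H]2C[C@@H](C(=O)OC(=O)OCC(C)C)C(O)/C=C\[C@](C)(O)C[C@@H](OC(=O)/C(C)=C\C)[C@@H]12 | intermediate
35 | (3aS,4R,6R,7Z,10S,11aR)-6,9-dihydroxy-10-(hydroxymethyl)-6-methyl-3-methylidene-2-oxo-2,3,3a,4,5,6,9,10,11,11a-decahydrocyclodeca[b]furan-4-yl (2Z)-2-methylbut-2-enoate (both C9 epimers) | C=C1C(=O)O[C@@H]2C[C@@H](CO)C(O)/C=C\[C@](C)(O)C[C@@H](OC(=O)/C(C)=C\C)[C@@H]12 | intermediate
36 | CNP0219400.1, (3aS,4R,6R,7Z,10S,11aR)-6-hydroxy-10-(hydroxymethyl)-6-methyl-3-methylidene-2,9-dioxo-2,3,3a,4,5,6,9,10,11,11a-decahydrocyclodeca[b]furan-4-yl (2Z)-2-methylbut-2-enoate | C=C1C(=O)O[C@@H]2C[C@@H](CO)C(=O)/C=C\[C@](C)(O)C[C@@H](OC(=O)/C(C)=C\C)[C@@H]12 | target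

## Step count and least certain steps

Total step count: 20 (steps 7, 8 and 12 prepare the two side reagents 15 and 23).
Longest linear sequence: 17 steps (steps 1–6, 9–11 and 13–20).

**Step 16 (key step).** The most likely failure is that ring closure loses to other fates of the two radicals. The 10-endo addition is entropically and transannularly costly, so 29 may be reduced, oxidised or added to a second molecule before it finds C2. The ring radical 30 may add across the ring to the enone carbon C6 (a 6-exo Giese-type closure) before copper captures it. The product, still enolisable at C3, may also be oxidised again, and the acidic medium may erode the cis-enone or the silyl ether.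
Fallback (known polar chemistry, from 27 back to 31): the lactone is closed first by iodolactonisation of 27 (I2, NaHCO3, MeCN, 0 °C; 5-exo attack of the carboxylate on the iodonium ion of the vinyl group, trans product under equilibrating conditions), giving the iodomethyl lactone hydroxy ester F1. Dess–Martin oxidation gives the iodomethyl lactone β-keto ester F2. Intramolecular C-alkylation of the β-keto ester by the primary iodide (Cs2CO3, MeCN, high dilution) then forms C2–C3 and arrives at 31.

**Step 9.** Poor facial selectivity relative to C7 is the likely problem: the quaternary β-centre differentiates the aldehyde faces only weakly, so up to half of the material may end in the other syn diastereomer.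
Fallback (chelation control instead of the non-chelating silyl ether, from 9 back to 20): selective silylation of the primary hydroxyl of 9 (Et3SiCl, imidazole, −40 °C) gives the mono-silyl ether F3, and dithioacetal hydrolysis as in step 6 gives the β-hydroxy aldehyde F4. Indium-mediated addition of 15 in THF/H2O then runs through a chelate between the free tertiary hydroxyl and the aldehyde, the arrangement that favours 1,3-anti diols, and gives the diol ester F5. Angeloylation as in step 10 (the tertiary hydroxyl is inert) gives F6, and Et3SiOTf/2,6-lutidine silylates the tertiary hydroxyl to return to 20.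

**Step 19.** Conjugate hydride addition to the exocyclic methylene lactone may compete with reduction of the activated carboxyl group, since borohydride is known to saturate such lactones.
Fallback (masking of the Michael acceptor, from 33 back to 35): dimethylamine (THF, 0 °C) adds to the methylene lactone of 33 to give the amino acid F7. Activation with i-BuOCOCl/N-methylmorpholine gives the mixed anhydride F8, and NaBH4 reduces it to the amino triol F9. Quaternisation with MeI gives the ammonium iodide F10, and aqueous NaHCO3 eliminates trimethylamine to restore the methylene group, arriving at 35.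

**Step 7.** Self-condensation and oligomerisation of acrolein under amine catalysis may outrun the cross-coupling, because acrolein is both the better acceptor and the better electrophile.
Fallback (hydroalumination instead of amine catalysis, from 12 back to 14): i-Bu2AlH with N-methylmorpholine N-oxide in THF adds across tert-butyl propiolate to give the α-aluminated acrylate F11, which adds 1,2 to the aldehyde of 12 and gives 14 after aqueous work-up.

## Further compounds

F1 | step 16 | 2-(trimethylsilyl)ethyl hydroxy ester carrying the trans-5-(iodomethyl)-3-methylidene-γ-lactone (iodolactone of 27) | C=C1C(=O)O[C@H](CI)[C@H]1[C@H](OC(=O)/C(C)=C\C)C[C@@](C)(O[Si](CC)(CC)CC)/C=C\C(O)CC(=O)OCC[Si](C)(C)C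
F2 | step 16 | iodomethyl lactone β-keto ester (oxidation product of F1) | C=C1C(=O)O[C@H](CI)[C@H]1[C@H](OC(=O)/C(C)=C\C)C[C@@](C)(O[Si](CC)(CC)CC)/C=C\C(=O)CC(=O)OCC[Si](C)(C)C
F3 | step 9 | (2R,3Z)-1-(1,3-dithian-2-yl)-2-methyl-5-(triethylsilyloxy)pent-3-en-2-ol | C[C@](O)(/C=C\CO[Si](CC)(CC)CC)CC1SCCCS1
F4 | step 9 | (3R,4Z)-3-hydroxy-3-methyl-6-(triethylsilyloxy)hex-4-enal | C[C@](O)(/C=C\CO[Si](CC)(CC)CC)CC=O
F5 | step 9 | tert-butyl (3R,4R,6R,7Z)-3-ethenyl-4,6-dihydroxy-6-methyl-2-methylidene-9-(triethylsilyloxy)non-7-enoate | C=C[C@@H]([C@H](O)C[C@@](C)(O)/C=C\CO[Si](CC)(CC)CC)C(=C)C(=O)OC(C)(C)C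
F6 | step 9 | tert-butyl (3R,4R,6R,7Z)-3-ethenyl-6-hydroxy-6-methyl-4-{[(2Z)-2-methylbut-2-enoyl]oxy}-2-methylidene-9-(triethylsilyloxy)non-7-enoate | C=C[C@@H]([C@H](OC(=O)/C(C)=C\C)C[C@@](C)(O)/C=C\CO[Si](CC)(CC)CC)C(=C)C(=O)OC(C)(C)C
F7 | step 19 | dimethylamine adduct of 33 (3-[(dimethylamino)methyl] lactone acid) | CN(C)CC1C(=O)O[C@@H]2C[C@@H](C(=O)O)C(O)/C=C\[C@](C)(O)C[C@@H](OC(=O)/C(C)=C\C)[C@@H]12
F8 | step 19 | isobutyl carbonic anhydride of F7 | CN(C)CC1C(=O)O[C@@H]2C[C@@H](C(=O)OC(=O)OCC(C)C)C(O)/C=C\[C@](C)(O)C[C@@H](OC(=O)/C(C)=C\C)[C@@H]12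
F9 | step 19 | dimethylamine adduct of 35 (amino triol) | CN(C)CC1C(=O)O[C@@H]2C[C@@H](CO)C(O)/C=C\[C@](C)(O)C[C@@H](OC(=O)/C(C)=C\C)[C@@H]12
F10 | step 19 | trimethylammonium iodide of F9 | C[N+](C)(C)CC1C(=O)O[C@@H]2C[C@@H](CO)C(O)/C=C\[C@](C)(O)C[C@@H](OC(=O)/C(C)=C\C)[C@@H]12.[I-]
F11 | step 7 | tert-butyl 2-(diisobutylalumanyl)prop-2-enoate | C=C(C(=O)OC(C)(C)C)[Al](CC(C)C)CC(C)C
A1 | alternative 1 | thirteen-membered cyclic allylic ether with C1 tributylstannane | CCCC[Sn](CCCC)(CCCC)C1OCC(CO[Si](CC)(CC)CC)=C[C@H](OCc2ccc(OC)cc2)C[C@@](C)(O[Si](C)(C)C(C)(C)C)/C=C\C2OC(C)(C)OC[C@@H]2C1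
A2 | alternative 1 | ten-membered homoallylic alcohol from the ring contraction | C=C(CO[Si](CC)(CC)CC)[C@H]1[C@H](O)C[C@@H](COC2(C)C)C(O2)/C=C\[C@](C)(O[Si](C)(C)C(C)(C)C)C[C@H]1OCc3ccc(OC)cc3
A3 | alternative 2 | ten-membered (4Z,6Z)-diene methylene lactone | C=C1C(=O)O[C@@H]2C[C@@H](CO[Si](C)(C)C(C)(C)C)/C=C\C=C(C)/C[C@@H](OC(=O)/C(C)=C\C)[C@@H]12
A4 | alternative 2 | bridged 1,2-dioxine endoperoxide | C=C1C(=O)O[C@@H]2C[C@@H](CO[Si](C)(C)C(C)(C)C)[C@H]3C=C[C@](C)(OO3)C[C@@H](OC(=O)/C(C)=C\C)[C@@H]12
A5 | alternative 3 | 3-(bromomethyl)butenolide tethered to the C9 aldehyde | O=CC[C@@](C)(O[Si](CC)(CC)CC)/C=C\C(=O)[C@H](CO[Si](C)(C)C(C)(C)C)C[C@H]1OC(=O)C(CBr)=C1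
A6 | alternative 3 | germacranolide C9 alcohol, C9 epimer of the target carbinol | C=C1C(=O)O[C@@H]2C[C@@H](CO[Si](C)(C)C(C)(C)C)C(=O)/C=C\[C@](C)(O[Si](CC)(CC)CC)C[C@H](O)[C@@H]12
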